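**Plan**

- Numbering: ring carbons C1 (alkene carbon bearing isopropyl), C2 (alkene CH), C3/C4 (epoxide, methyl on C4), C5–C7, C8 (bearing the CH2OH carbon C19), C9 (ketone), C10, C11, C12 (methyl), C13 (hydroxyl), C14 (enone C=O).
- Enabling feature: in the 14-membered ring the epoxide lies on the γ,δ-bond C3–C4 of the C14=O/C1=C2 enone, so the target is the mono-epoxide of a ring (1E,3Z)-dienone whose C2–C3 single bond joins two sp2 carbons and can be made by cross-coupling two alkenyl partners of fixed geometry.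
- Cuts, in retrosynthetic order: the epoxide C–O bonds (back to C3=C4); C2–C3 (ring opening to alkenylstannane/enol triflate); C1–C2 and C14–C1 (formyl carbon and isobutyl group off a C14 amide); C8–C9 (aldol); C4–C5 (carbocupration of propyne).
- Forward: a C3–C8/C19 acyl oxazolidinone and a C9–C14 aldehyde are joined at C8–C9, the chain is elaborated to the C3 stannane and C2 triflate, the only ring is closed at C2–C3, and C9 oxidation, epoxidation and desilylation finish.
- Stereochemistry: C12 from (R)-citronellic acid; C13 from auxiliary-controlled enolate hydroxylation; C8 from the oxazolidinone syn-aldol; 3Z from syn-carbocupration/iodination and 1E from the enol triflate, both retained in the coupling; C3/C4 from a chiral-dioxirane epoxidation.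

Key step: step 16

Remark: C9 is carried as a triethylsilyl ether until after ring closure, because a C9 ketone would compete in the enolate formylation at C1 and would make C8 base-labile; the tin group is trimethylstannyl for fast transmetalation.

**Route**

Step 1
Reactants: 1 tert-butyl[(5-bromopentyl)oxy]dimethylsilane; 2 propyne
Product: 5 tert-butyl{[(Z)-7-iodo-6-methylhept-6-en-1-yl]oxy}dimethylsilane, via alkylmagnesium bromide 3 (not isolated), via alkenylcopper 4 (not isolated)
Conditions: Mg, Et2O; CuBr·SMe2, Et2O/Me2S, −45 °C; propyne, −25 °C; I2, THF, −78 → 0 °C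
Reagents that add atoms: iodine, II
Why: Carbocupration of a terminal alkyne is a syn addition that puts the alkyl group on the internal carbon (C4) and copper on C3, and iodinolysis with retention should give the (Z)-iodoalkene in which iodine and the C5 chain are cis.

Step 2
Reactants: 5 tert-butyl{[(Z)-7-iodo-6-methylhept-6-en-1-yl]oxy}dimethylsilane
Product: 8 (Z)-7-iodo-6-methylhept-6-enoic acid, via primary alcohol 6 (not isolated), via aldehyde 7 (not isolated)
Conditions: CrO3, H2SO4, acetone/H2O, 0 °C → rt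
Reagents that add atoms: water, O
Why: Jones oxidation, in which the acidic medium cleaves the primary silyl ether and chromic acid takes the alcohol through the aldehyde hydrate to the acid while the iodoalkene is inert.

Step 3
Reactants: 8 (Z)-7-iodo-6-methylhept-6-enoic acid; 9 (R)-4-benzyl-1,3-oxazolidin-2-one
Product: 11 (R)-4-benzyl-3-[(Z)-7-iodo-6-methylhept-6-enoyl]-1,3-oxazolidin-2-one, via mixed pivalic anhydride 10 (not isolated)
Conditions: PivCl, Et3N, THF, −20 °C; then LiCl, 9, −20 °C → rt
Reagents that add atoms: none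
Why: N-Acylation of the oxazolidinone through the mixed pivalic anhydride, whose hindered pivaloyl carbonyl directs attack to the wanted acyl group.

Step 4
Reactants: 12 (R)-citronellic acid [(R)-3,7-dimethyloct-6-enoic acid]; 13 (S)-4-benzyl-1,3-oxazolidin-2-one
Product: 15 (S)-4-benzyl-3-[(R)-3,7-dimethyloct-6-enoyl]-1,3-oxazolidin-2-one, via mixed pivalic anhydride 14 (not isolated)
Conditions: PivCl, Et3N, THF, −20 °C; then LiCl, 13, −20 °C → rt
Reagents that add atoms: none
Why: The same mixed-anhydride N-acylation attaches the auxiliary that will control C13, the C12 centre coming unchanged from the acid.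

Step 5
Reactants: 15 (S)-4-benzyl-3-[(R)-3,7-dimethyloct-6-enoyl]-1,3-oxazolidin-2-one
Product: 17 (S)-4-benzyl-3-[(2S,3R)-2-hydroxy-3,7-dimethyloct-6-enoyl]-1,3-oxazolidin-2-one, via sodium enolate 16 (not isolated)
Conditions: NaN(SiMe3)2, THF, −78 °C; 2-(phenylsulfonyl)-3-phenyloxaziridine, −78 °C; AcOH
Reagents that add atoms: 2-(phenylsulfonyl)-3-phenyloxaziridine, O=S(=O)(c1ccccc1)N1OC1c1ccccc1
Why: Electrophilic hydroxylation of the chelated (Z)-imide enolate by the N-sulfonyloxaziridine takes place on the face opposite the benzyl group of the (S)-auxiliary, which should set C13 as S next to the existing C12 centre.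

Step 6
Reactants: 17 (S)-4-benzyl-3-[(2S,3R)-2-hydroxy-3,7-dimethyloct-6-enoyl]-1,3-oxazolidin-2-one
Product: 18 (2S,3R)-2-hydroxy-N-methoxy-N,3,7-trimethyloct-6-enamide
Conditions: MeONHMe·HCl, AlMe3, CH2Cl2, −15 → 0 °C
Reagents that add atoms: N,O-dimethylhydroxylamine hydrochloride, CNOC.Cl
Why: Aluminium-amide transamination of the imide to the Weinreb amide, helped by the free α-hydroxyl as its aluminium alkoxide, releases the auxiliary without touching C13.

Step 7
Reactants: 18 (2S,3R)-2-hydroxy-N-methoxy-N,3,7-trimethyloct-6-enamide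
Product: 19 (2S,3R)-2-[(tert-butyldimethylsilyl)oxy]-N-methoxy-N,3,7-trimethyloct-6-enamide
Conditions: TBSOTf, 2,6-lutidine, CH2Cl2, −78 → 0 °C
Reagents that add atoms: tert-butyldimethylsilyl triflate, CC(C)(C)[Si](C)(C)OS(=O)(=O)C(F)(F)F
Why: Silylation of the hindered secondary alcohol with the silyl triflate gives the ether that carries the C13 oxygen to the end.

Step 8
Reactants: 19 (2S,3R)-2-[(tert-butyldimethylsilyl)oxy]-N-methoxy-N,3,7-trimethyloct-6-enamide
Product: 21 (2S,3R)-2-[(tert-butyldimethylsilyl)oxy]-N-methoxy-N,3-dimethyl-6-oxohexanamide, via ozonide 20 (not isolated)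
Conditions: O3, CH2Cl2, −78 °C; then PPh3, −78 °C → rt
Reagents that add atoms: ozone, [O-][O+]=O
Why: Ozonolysis with reductive work-up cleaves the only alkene, the trisubstituted C9=C(CH3)2 bond, to the C9 aldehyde.

Step 9
Reactants: 11 (R)-4-benzyl-3-[(Z)-7-iodo-6-methylhept-6-enoyl]-1,3-oxazolidin-2-one; 21 (2S,3R)-2-[(tert-butyldimethylsilyl)oxy]-N-methoxy-N,3-dimethyl-6-oxohexanamide
Product: 23 syn-aldol adduct (C8–C9 bond formed; 8R,9S,12R,13S), via dibutylboron enolate 22 (not isolated)
Conditions: Bu2BOTf, iPr2NEt, CH2Cl2, −78 → 0 °C; then 21, −78 → 0 °C; pH 7 buffer, MeOH, H2O2, 0 °C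
Reagents that add atoms: none
Why: Evans syn-aldol in which the (Z)-boron enolate adds to the aldehyde through a closed chair transition state on the face away from the benzyl group of the (R)-auxiliary, which should set C8 (8R here, the same arrangement in space that is named 8S once C19 is reduced) together with the temporary C9 carbinol.

Step 10
Reactants: 23 syn-aldol adduct
Product: 24 (2S,3R,6S,7S,11Z)-2-[(tert-butyldimethylsilyl)oxy]-6-hydroxy-7-(hydroxymethyl)-12-iodo-N-methoxy-N,3,11-trimethyldodec-11-enamide (C9,C19-diol)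
Conditions: NaBH4, THF/H2O, 0 °C → rt
Reagents that add atoms: none
Why: Borohydride reduces the activated imide carbonyl to the C19 primary alcohol with release of the auxiliary, while the hindered Weinreb amide and the iodoalkene should be left alone.

Step 11
Reactants: 24 C9,C19-diol
Product: 26 C19 tert-butyldimethylsilyl C9 triethylsilyl bis-ether of 24, via C19 mono-silyl ether 25 (not isolated)
Conditions: TBSCl, imidazole, DMF, 0 °C; then TESCl, 0 °C → rt
Reagents that add atoms: tert-butyldimethylsilyl chloride, CC(C)(C)[Si](C)(C)Cl; triethylsilyl chloride, CC[Si](CC)(CC)Cl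
Why: Stepwise silylation in one flask, the primary C19 hydroxyl reacting first with the bulkier chlorosilane and the remaining secondary C9 hydroxyl then taking the more labile triethylsilyl group.

Step 12
Reactants: 26 bis-silyl ether Weinreb amide; 27 isobutylmagnesium bromide
Product: 28 isobutyl ketone (C14 ketone with C1 and the isopropyl group; C3 alkenyl iodide; 8S,9S,12R,13S)
Conditions: THF, 0 °C → rt; aq. NH4Cl
Reagents that add atoms: none
Why: Grignard addition to the Weinreb amide stops at the chelated tetrahedral intermediate and should give the ketone without over-addition.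

Step 13
Reactants: 28 isobutyl ketone with C3 alkenyl iodide
Product: 29 (Z)-alkenyltrimethylstannane ketone
Conditions: (Me3Sn)2, Pd(PPh3)4 (5 mol %), toluene, 80 °C
Reagents that add atoms: hexamethylditin, C[Sn](C)(C)[Sn](C)(C)C
Why: Palladium-catalysed stannylation (oxidative addition of zerovalent palladium to C–I, transmetalation with the ditin, reductive elimination) proceeds with retention of the (Z)-geometry and tolerates the ketone and the silyl ethers.

Step 14
Reactants: 29 (Z)-alkenyltrimethylstannane ketone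
Product: 31 hydroxymethylene ketone (formyl carbon C2 on C1), via lithium enolate 30 (not isolated)
Conditions: LiN(iPr)2, THF, −78 °C; HCO2CH2CF3, −78 °C; aq. NH4Cl
Reagents that add atoms: 2,2,2-trifluoroethyl formate, O=COCC(F)(F)F
Why: Kinetic deprotonation occurs at the C1 methylene and not at the hindered, oxygen-bearing C13 methine, and the enolate is C-formylated by the activated formate (crossed Claisen condensation) to the hydroxymethylene ketone that supplies C2.

Step 15
Reactants: 31 hydroxymethylene ketone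
Product: 32 seco (E)-enol triflate / (Z)-alkenylstannane (C9 triethylsilyl ether; C13 and C19 tert-butyldimethylsilyl ethers)
Conditions: DBU, PhNTf2, CH2Cl2, 0 °C → rt
Reagents that add atoms: N-phenylbis(trifluoromethanesulfonimide), O=S(=O)(N(c1ccccc1)S(=O)(=O)C(F)(F)F)C(F)(F)F
Why: O-Sulfonylation of the formyl-derived enolate oxygen under non-chelating amidinium conditions, where the enolate prefers the extended form with oxygen anti to the C14 carbonyl, should give the (E)-enol triflate, and the mild triflimide leaves the alkenylstannane intact.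

Step 16
Reactants: 32 seco (E)-enol triflate / (Z)-alkenylstannane
Product: 33 (2E,4Z,9S,10S,13R,14S)-14-[(tert-butyldimethylsilyl)oxy]-9-{[(tert-butyldimethylsilyl)oxy]methyl}-5,13-dimethyl-2-(propan-2-yl)-10-[(triethylsilyl)oxy]cyclotetradeca-2,4-dien-1-one (ring (1E,3Z)-dienone in the plan numbering)
Conditions: Pd2(dba)3 (10 mol %), AsPh3 (40 mol %), LiCl, DMF, 0.001 M, slow addition, 40 °C, dark
Reagents that add atoms: none
Why: Zerovalent palladium inserts into the C2–OTf bond (chloride from LiCl stabilising the alkenylpalladium), the C3 alkenylstannane transmetalates intramolecularly, and C2–C3 reductive elimination releases the diene and the catalyst. The closest known reaction type is the macrocyclising Stille coupling of an alkenyl triflate with an alkenylstannane within one chain. The 14-membered carbocycle closes end-to-end at the sp2–sp2 C2–C3 bond through a cyclic diorganopalladium intermediate, under high dilution with slow addition so that ring closure outruns oligomerisation. No stereocentre is formed; the (1E) geometry from the triflate and the (3Z) geometry from the stannane are carried over with retention, because oxidative addition, transmetalation and reductive elimination all retain configuration at sp2 carbon. The step needs clean intramolecular coupling without alkene isomerisation, epimerisation or protodestannylation, which the neutral base-free medium, the fast-transferring trimethylstannyl group with AsPh3 as ligand, and the masking of C9 as a silyl ether (no enolisable carbonyl next to C8) should secure.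

Step 17
Reactants: 33 macrocyclic dienone with C9 triethylsilyl ether
Product: 34 C9 alcohol of the macrocyclic dienone (8S,9S,12R,13S)
Conditions: PPTS, MeOH/CH2Cl2, 0 °C
Reagents that add atoms: none
Why: Mild acid methanolysis removes the triethylsilyl ether considerably faster than the two tert-butyldimethylsilyl ethers.

Step 18
Reactants: 34 C9 alcohol
Product: 35 (2E,4Z,9S,13R,14S)-14-[(tert-butyldimethylsilyl)oxy]-9-{[(tert-butyldimethylsilyl)oxy]methyl}-5,13-dimethyl-2-(propan-2-yl)cyclotetradeca-2,4-diene-1,10-dione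
Conditions: Dess–Martin periodinane, pyridine, CH2Cl2, 0 °C → rt
Reagents that add atoms: none
Why: Dess–Martin oxidation under buffered, non-basic conditions should give the C9 ketone without epimerising C8 or eliminating the β-silyloxy group.

Step 19
Reactants: 35 macrocyclic (1E,3Z)-dienone diketone
Product: 36 (3S,4R)-epoxide of 35 (C13 and C19 tert-butyldimethylsilyl ethers)
Conditions: 1,2:4,5-di-O-isopropylidene-β-L-erythro-2,3-hexodiulo-2,6-pyranose (L-fructose-derived ketone, 30 mol %), KHSO5 (as 2KHSO5·KHSO4·K2SO4), K2CO3, Bu4NHSO4, Na2B4O7 buffer, MeCN/CH2(OMe)2/H2O, 0 °C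
Reagents that add atoms: potassium peroxymonosulfate, [K+].[O-]S(=O)(=O)OO
Why: Shi epoxidation, in which the electrophilic chiral dioxirane attacks the distal, electron-richer C3=C4 alkene and not the carbonyl-conjugated C1=C2, and with the C3 hydrogen in the hindered position of the spiro transition state the L-series ketone should deliver oxygen to the face that gives the (3S,4R)-epoxide.

Step 20
Reactants: 36 bis-silyl epoxide
Product: 37 target CNP0110598.2 (1E,3S,4R,8S,12R,13S)
Conditions: HF·pyridine, pyridine, THF, 0 °C → rt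
Reagents that add atoms: none
Why: Buffered fluoride desilylation cleaves both silyl ethers while the trisubstituted epoxide, the β-hydroxy ketone and the α-hydroxy enone should tolerate the nearly neutral medium.

**Compound list**

1 | tert-butyl[(5-bromopentyl)oxy]dimethylsilane | BrCCCCCO[Si](C)(C)C(C)(C)C | starting material
2 | propyne | CC#C | starting material
3 | [5-(tert-butyldimethylsilyloxy)pentyl]magnesium bromide (not isolated) | Br[Mg]CCCCCO[Si](C)(C)C(C)(C)C | intermediate
4 | (Z)-[7-(tert-butyldimethylsilyloxy)-2-methylhept-1-en-1-yl]copper, as its MgBr2/SMe2 complex (not isolated) | [Cu]/C=C(/C)CCCCCO[Si](C)(C)C(C)(C)C | intermediate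
5 | tert-butyl{[(Z)-7-iodo-6-methylhept-6-en-1-yl]oxy}dimethylsilane | I/C=C(/C)CCCCCO[Si](C)(C)C(C)(C)C | intermediate
6 | (Z)-7-iodo-6-methylhept-6-en-1-ol (not isolated) | I/C=C(/C)CCCCCO | intermediate
7 | (Z)-7-iodo-6-methylhept-6-enal (not isolated) | I/C=C(/C)CCCCC=O | intermediate
8 | (Z)-7-iodo-6-methylhept-6-enoic acid | I/C=C(/C)CCCCC(=O)O | intermediate
9 | (R)-4-benzyl-1,3-oxazolidin-2-one | O=C1OC[C@@H](Cc2ccccc2)N1 | starting material
10 | (Z)-7-iodo-6-methylhept-6-enoic pivalic anhydride (not isolated) | I/C=C(/C)CCCCC(=O)OC(=O)C(C)(C)C | intermediate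
11 | (R)-4-benzyl-3-[(Z)-7-iodo-6-methylhept-6-enoyl]-1,3-oxazolidin-2-one | I/C=C(/C)CCCCC(=O)N1[C@H](Cc2ccccc2)COC1=O | intermediate
12 | (R)-citronellic acid, (R)-3,7-dimethyloct-6-enoic acid | CC(C)=CCC[C@@H](C)CC(=O)O | starting material
13 | (S)-4-benzyl-1,3-oxazolidin-2-one | O=C1OC[C@H](Cc2ccccc2)N1 | starting material
14 | (R)-3,7-dimethyloct-6-enoic pivalic anhydride (not isolated) | CC(C)=CCC[C@@H](C)CC(=O)OC(=O)C(C)(C)C | intermediate
15 | (S)-4-benzyl-3-[(R)-3,7-dimethyloct-6-enoyl]-1,3-oxazolidin-2-one | CC(C)=CCC[C@@H](C)CC(=O)N1[C@@H](Cc2ccccc2)COC1=O | intermediate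
16 | sodium (Z)-enolate of 15 (not isolated) | CC(C)=CCC[C@@H](C)/C=C(\O[Na])N1[C@@H](Cc2ccccc2)COC1=O | intermediate
17 | (S)-4-benzyl-3-[(2S,3R)-2-hydroxy-3,7-dimethyloct-6-enoyl]-1,3-oxazolidin-2-one | CC(C)=CCC[C@@H](C)[C@H](O)C(=O)N1[C@@H](Cc2ccccc2)COC1=O | intermediate
18 | (2S,3R)-2-hydroxy-N-methoxy-N,3,7-trimethyloct-6-enamide | CC(C)=CCC[C@@H](C)[C@H](O)C(=O)N(C)OC | intermediate
19 | (2S,3R)-2-[(tert-butyldimethylsilyl)oxy]-N-methoxy-N,3,7-trimethyloct-6-enamide | CC(C)=CCC[C@@H](C)[C@H](O[Si](C)(C)C(C)(C)C)C(=O)N(C)OC | intermediate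
20 | secondary ozonide (1,2,4-trioxolane) of 19, ring carbon from C9 unassigned (not isolated) | CC1(C)OOC(CC[C@@H](C)[C@H](O[Si](C)(C)C(C)(C)C)C(=O)N(C)OC)O1 | intermediate
21 | (2S,3R)-2-[(tert-butyldimethylsilyl)oxy]-N-methoxy-N,3-dimethyl-6-oxohexanamide (C9 aldehyde, C14 Weinreb amide) | O=CCC[C@@H](C)[C@H](O[Si](C)(C)C(C)(C)C)C(=O)N(C)OC | intermediate
22 | dibutylboron (Z)-enolate of 11 (not isolated) | I/C=C(/C)CCC/C=C(\OB(CCCC)CCCC)N1[C@H](Cc2ccccc2)COC1=O | intermediate
23 | syn-aldol adduct: N-acyl (R)-4-benzyloxazolidinone with C19 as imide carbonyl, C8 bearing the (Z)-5-iodo-4-methylpent-4-enyl chain, C9 hydroxyl, C12 methyl, C13 silyl ether, C14 Weinreb amide (8R,9S,12R,13S) | I/C=C(/C)CCC[C@@H](C(=O)N1[C@H](Cc2ccccc2)COC1=O)[C@@H](O)CC[C@@H](C)[C@H](O[Si](C)(C)C(C)(C)C)C(=O)N(C)OC | intermediate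
24 | (2S,3R,6S,7S,11Z)-2-[(tert-butyldimethylsilyl)oxy]-6-hydroxy-7-(hydroxymethyl)-12-iodo-N-methoxy-N,3,11-trimethyldodec-11-enamide | I/C=C(/C)CCC[C@@H](CO)[C@@H](O)CC[C@@H](C)[C@H](O[Si](C)(C)C(C)(C)C)C(=O)N(C)OC | intermediate
25 | C19 tert-butyldimethylsilyl ether of 24, C9 hydroxyl free (not isolated) | I/C=C(/C)CCC[C@@H](CO[Si](C)(C)C(C)(C)C)[C@@H](O)CC[C@@H](C)[C@H](O[Si](C)(C)C(C)(C)C)C(=O)N(C)OC | intermediate
26 | C19 tert-butyldimethylsilyl, C9 triethylsilyl bis-ether of 24 (8S,9S,12R,13S) | I/C=C(/C)CCC[C@@H](CO[Si](C)(C)C(C)(C)C)[C@@H](O[Si](CC)(CC)CC)CC[C@@H](C)[C@H](O[Si](C)(C)C(C)(C)C)C(=O)N(C)OC | intermediate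
27 | isobutylmagnesium bromide | CC(C)C[Mg]Br | starting material
28 | open-chain isobutyl ketone: C3 (Z)-alkenyl iodide, C19 and C13 tert-butyldimethylsilyl ethers, C9 triethylsilyl ether, C14 ketone (8S,9S,12R,13S) | I/C=C(/C)CCC[C@@H](CO[Si](C)(C)C(C)(C)C)[C@@H](O[Si](CC)(CC)CC)CC[C@@H](C)[C@H](O[Si](C)(C)C(C)(C)C)C(=O)CC(C)C | intermediate
29 | (Z)-alkenyltrimethylstannane analogue of 28 | C[Sn](C)(C)/C=C(/C)CCC[C@@H](CO[Si](C)(C)C(C)(C)C)[C@@H](O[Si](CC)(CC)CC)CC[C@@H](C)[C@H](O[Si](C)(C)C(C)(C)C)C(=O)CC(C)C | intermediate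
30 | lithium enolate of 29 towards C1, drawn as the Z(O) isomer (not isolated) | C[Sn](C)(C)/C=C(/C)CCC[C@@H](CO[Si](C)(C)C(C)(C)C)[C@@H](O[Si](CC)(CC)CC)CC[C@@H](C)[C@H](O[Si](C)(C)C(C)(C)C)/C(O[Li])=C/C(C)C | intermediate
31 | hydroxymethylene ketone (formyl carbon C2 on C1), drawn as the chelated enol in equilibrium with the keto aldehyde | C[Sn](C)(C)/C=C(/C)CCC[C@@H](CO[Si](C)(C)C(C)(C)C)[C@@H](O[Si](CC)(CC)CC)CC[C@@H](C)[C@H](O[Si](C)(C)C(C)(C)C)C(=O)/C(C(C)C)=C\O | intermediate
32 | seco C2 (E)-enol triflate / C3 (Z)-alkenyltrimethylstannane (8S,9S,12R,13S) | C[Sn](C)(C)/C=C(/C)CCC[C@@H](CO[Si](C)(C)C(C)(C)C)[C@@H](O[Si](CC)(CC)CC)CC[C@@H](C)[C@H](O[Si](C)(C)C(C)(C)C)C(=O)/C(C(C)C)=C/OS(=O)(=O)C(F)(F)F | intermediate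
33 | (2E,4Z,9S,10S,13R,14S)-14-[(tert-butyldimethylsilyl)oxy]-9-{[(tert-butyldimethylsilyl)oxy]methyl}-5,13-dimethyl-2-(propan-2-yl)-10-[(triethylsilyl)oxy]cyclotetradeca-2,4-dien-1-one | CC(C)/C1=C\C=C(\C)CCC[C@@H](CO[Si](C)(C)C(C)(C)C)[C@@H](O[Si](CC)(CC)CC)CC[C@@H](C)[C@H](O[Si](C)(C)C(C)(C)C)C1=O | intermediate
34 | (2E,4Z,9S,10S,13R,14S)-14-[(tert-butyldimethylsilyl)oxy]-9-{[(tert-butyldimethylsilyl)oxy]methyl}-10-hydroxy-5,13-dimethyl-2-(propan-2-yl)cyclotetradeca-2,4-dien-1-one | CC(C)/C1=C\C=C(\C)CCC[C@@H](CO[Si](C)(C)C(C)(C)C)[C@@H](O)CC[C@@H](C)[C@H](O[Si](C)(C)C(C)(C)C)C1=O | intermediate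
35 | (2E,4Z,9S,13R,14S)-14-[(tert-butyldimethylsilyl)oxy]-9-{[(tert-butyldimethylsilyl)oxy]methyl}-5,13-dimethyl-2-(propan-2-yl)cyclotetradeca-2,4-diene-1,10-dione | CC(C)/C1=C\C=C(\C)CCC[C@@H](CO[Si](C)(C)C(C)(C)C)C(=O)CC[C@@H](C)[C@H](O[Si](C)(C)C(C)(C)C)C1=O | intermediate
36 | (3S,4R)-epoxide of 35 (3S,4R,8S,12R,13S; 1E) | CC(C)/C1=C\[C@@H]2O[C@]2(C)CCC[C@@H](CO[Si](C)(C)C(C)(C)C)C(=O)CC[C@@H](C)[C@H](O[Si](C)(C)C(C)(C)C)C1=O | intermediate
37 | CNP0110598.2 (1E,3S,4R,8S,12R,13S) | CC(C)/C1=C\[C@@H]2O[C@]2(C)CCC[C@@H](CO)C(=O)CC[C@@H](C)[C@H](O)C1=O | target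

**Step count**

Total: 20 steps. Longest linear sequence: 17 steps (12 → 37, steps 4–8 and 9–20); the other branch (1 → 11) has 3 steps before the union.

**Steps most likely to fail**

1. Step 16. Ring closure may lose to oligomerisation, or transmetalation of the stannane that carries a cis alkyl chain may be so slow that the alkenylpalladium species decays. The fallback replaces tin by boron. It sets out from 28: Miyaura borylation (B2pin2, PdCl2(PPh3)2, PPh3, KOPh, toluene, 50 °C) should give the alkenyl pinacolboronate ketone F1. Formylation as in step 14 then gives the boronate hydroxymethylene ketone F2, and triflation as in step 15 gives the boronate enol triflate F3. Intramolecular Suzuki–Miyaura coupling (Pd(PPh3)4, K3PO4, dioxane, 60 °C, high dilution), in which a base-activated boronate transmetalates by a different pathway from a hindered stannane, closes the same C2–C3 bond and comes back to the route at 33.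

2. Step 19. Facial selectivity may be poor if the bias of the ring opposes that of the dioxirane, and peroxide may attack the enone or a ketone under the basic buffer. The fallback sets out from 35 and uses a Jacobsen–Katsuki epoxidation with [N,N'-bis(3,5-di-tert-butylsalicylidene)cyclohexane-1,2-diamine]MnCl, mCPBA and N-methylmorpholine N-oxide in CH2Cl2 at −78 °C. This is a metal-oxo oxidant suited to cis-configured conjugated alkenes, it follows a different stereochemical model and it avoids aqueous base; both antipodes of the diamine are available, so either sense of reagent control can be applied. It comes back to the route at 36 and makes no further compound (F0).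

3. Step 15. Sulfonylation may show poor E/Z control, or may occur on the C14 oxygen. The fallback fixes the geometry by thermodynamic control and sets out from 31: TsCl and Et3N in CH2Cl2 should give the enol tosylate F4 as a mixture of isomers whose geometry is immaterial. NaI in acetone then exchanges tosylate for iodide by addition–elimination to give the (E)-β-iodo enone F5; because iodide adds and leaves reversibly, the mixture should settle to the isomer with iodine anti to the C14 carbonyl. Stille ring closure of F5 between the alkenyl iodide and the alkenylstannane (Pd2(dba)3, AsPh3, DMF, high dilution) comes back to the route at 33.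

**Further compounds**

F1 | step 16 | alkenyl pinacolboronate ketone (boron in place of iodine in 28) | CC1(C)OB(OC1(C)C)/C=C(/C)CCC[C@@H](CO[Si](C)(C)C(C)(C)C)[C@@H](O[Si](CC)(CC)CC)CC[C@@H](C)[C@H](O[Si](C)(C)C(C)(C)C)C(=O)CC(C)C
F2 | step 16 | boronate hydroxymethylene ketone | CC1(C)OB(OC1(C)C)/C=C(/C)CCC[C@@H](CO[Si](C)(C)C(C)(C)C)[C@@H](O[Si](CC)(CC)CC)CC[C@@H](C)[C@H](O[Si](C)(C)C(C)(C)C)C(=O)/C(C(C)C)=C\O
F3 | step 16 | boronate (E)-enol triflate | CC1(C)OB(OC1(C)C)/C=C(/C)CCC[C@@H](CO[Si](C)(C)C(C)(C)C)[C@@H](O[Si](CC)(CC)CC)CC[C@@H](C)[C@H](O[Si](C)(C)C(C)(C)C)C(=O)/C(C(C)C)=C/OS(=O)(=O)C(F)(F)F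
F0 | step 19 | none | none
F4 | step 15 | enol tosylate of 31 (E/Z mixture at C1=C2) | C[Sn](C)(C)/C=C(/C)CCC[C@@H](CO[Si](C)(C)C(C)(C)C)[C@@H](O[Si](CC)(CC)CC)CC[C@@H](C)[C@H](O[Si](C)(C)C(C)(C)C)C(=O)C(C(C)C)=COS(=O)(=O)c1ccc(C)cc1
F5 | step 15 | (E)-β-iodo enone with C3 alkenylstannane | C[Sn](C)(C)/C=C(/C)CCC[C@@H](CO[Si](C)(C)C(C)(C)C)[C@@H](O[Si](CC)(CC)CC)CC[C@@H](C)[C@H](O[Si](C)(C)C(C)(C)C)C(=O)/C(C(C)C)=C/I
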